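## Structural features

The target 19 is a flavanone. Ring A (C4a, C5 to C8, C8a) carries methoxy groups at C5 and C7 and the ring oxygen O1 at C8a. Ring C is completed by C2, C3 and the C4 carbonyl, and ring B, a 3,4,5-trimethoxyphenyl group, is attached at C2. C2 (S) is the only stereocentre and has no stereogenic neighbour, so nothing in the molecule can relay or repair its configuration. It is benzylic, bears the aryl ether oxygen and lies β to the C4 ketone. Base can therefore open ring C to the 2'-hydroxychalcone by retro-oxa-Michael reaction and reclose it without control, and acid can ionise the C2–O1 bond. Both arenes are electron-rich, and C4 at the carbinol level is a 2,4,6-trioxygenated benzylic position that ionises easily. The real difficulty is a 1,3,5-trioxygenated ring A with exactly one carbon substituent, which invites regiochemical trouble in any substitution of a phloroglucinol, combined with a single labile stereocentre. The key step uses the alternation on ring A: the oxygenated carbons C8a, C7 and C5 alternate with C8–H, C6–H and the chain-bearing C4a. This is the pattern formed when a 3-alkoxy vinylketene (C8a, C8, C7, C6) is joined to a 1-alkoxyalkyne (C5, C4a), with C8a arriving as the free phenol that later becomes O1.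

## Logic of the disconnections

19 to 18: no skeletal bond is cut; the C4 carbonyl is taken back to a secondary carbinol. With C4 at the alcohol level ring C has no carbonyl to drive β-elimination of O1, so C2 cannot racemise at any earlier stage. The gain is in reactivity, not size. The forward step must oxidise a benzylic alcohol on an electron-rich ring without acid or base.

18 to 17 to 16: the O–Si bond at C4 is cut, then the O1–C2 bond of ring C. This opens the heterocycle to a chain and reduces the C2 problem to the configuration of a secondary benzylic alcohol. The forward closure is an intramolecular displacement by the C8a phenol with inversion, so 16 must be R at that carbon. The C4 oxygen must stay masked so that only one hydroxyl can be activated, and the activation must not ionise the benzylic centre.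

16 to 15: the O–Si bond of the future C2 carbinol is cut. The carbinol has to be masked while ring A is built, because a free alcohol would be acylated by ketene intermediates. The forward step must remove the more labile of two silyl ethers without acid strong enough to ionise C4.

15 to 8 and 10: the bonds C4a–C8a, C5–C6 and C8–C8a of ring A are cut. Ring A falls into a four-carbon and a two-carbon piece in which every oxygen is already in place, so no phloroglucinol has to be substituted selectively. The forward step needs one regiochemical outcome in the ketene–alkyne union, and the silyl ethers and the remote stereocentre must survive neutral heating.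

10 to 9: the O–CH3 bond is cut, which leads to a commercial dione. The forward step must alkylate on oxygen without opening the strained ring.

8 to 7 to 4 and 6 (6 from 5): the O–Si bond is cut, then the bond between the alkyne carbon and the carbinol carbon (the future C4a–C4 bond). This separates a two-carbon alkoxyacetylide from a three-carbon aldehyde that holds the stereocentre. The forward addition must outrun enolisation of a β-silyloxy aldehyde; the configuration of the new carbinol is irrelevant because it ends as the ketone.

4 to 3 to 2 to 1: the aldehyde is traced to an ester, the O–Si bond is cut, and the benzylic C–H bond of the carbinol is traced to a ketone. The only stereocentre then comes from a catalytic enantioselective reduction of a commercial aryl β-keto ester, and no alkene cleavage next to an electron-rich arene is needed. The forward reduction must give the R carbinol, which one later inversion turns into 2S.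

## Other disconnections considered

Alternative 1: The cut passes through C4–C4a, C5–C6, C7–C8 and C4a–C8a of ring A and O1–C2 of ring C, leading back to 3,4,5-trimethoxycinnamic acid A2 and three malonyl extender units. In the forward sense a ligase would activate A2 as a thioester, a chalcone synthase would extend it three times and fold the chain by Claisen condensation to the chalcone A3, and a chalcone isomerase would close ring C by oxa-Michael addition to (S)-5,7-dihydroxy-2-(3,4,5-trimethoxyphenyl)chroman-4-one A1.
- In favour: five bonds, two rings and the stereocentre would form in one aqueous pot, and the isomerase delivers the 2S configuration of the target. On step economy (about three operations against eleven) and on directness of stereocontrol this plan is the better one.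
- Against it here: the starter unit is a bulky, fully methylated aryl group far from the 4-hydroxyphenyl unit the three enzymes normally process, so acceptance at each active site is an open question. A1 also lacks the two methyl ethers of ring A. The C5 hydroxyl is hydrogen-bonded to the C4 carbonyl and would need basic alkylation, the conditions under which a flavanone opens to its chalcone, so C2 is put at risk at the end.
- Comparison: the chosen plan places both methoxy groups while ring A is built and meets the ketone only in a neutral last step, which is its structural advantage. Mechanistically both build ring A from open-chain units (Claisen folding against a pericyclic cascade) and are equal in regiochemical certainty.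

Alternative 2: The cut is at O1–C2 and C3–C4, so ring C is formed by a [4+2] cycloaddition. Ring A is bought as 2-hydroxy-4,6-dimethoxybenzaldehyde A5, and ring B with C2–C3 as 3,4,5-trimethoxystyrene A6. Forward, A5 would be acetalised with an orthoformate and ionised by a chiral phosphoric acid to the alkoxy ortho-quinone methide A7, which would add A6 to give (2S,4S)-4,5,7-trimethoxy-2-(3,4,5-trimethoxyphenyl)chromane A4. Hydrolysis of the C4 methyl ether would lead to 18 and the oxidation of step 11 to 19.
- In favour: the plan is convergent, the ring A pattern is purchased, and C2 is created by catalyst control in the ring-forming step. C4 is carried below the ketone level until the end, in which respect the two plans are equal and even share 18. About four steps make it the better plan on step economy.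
- Against it here: facial control must come from an ion pair between the phosphate and an oxocarbenium-like diene, while A6 has no hydrogen-bond donor to organise the transition state. A stepwise cationic path through a benzylic cation at C2 would leak stereochemistry. The electron-rich arenes could intercept the cation by Friedel–Crafts alkylation, and acid hydrolysis of A4 runs through the C4 cation, from which cycloreversion is conceivable.
- Comparison: the alternative sets C2 in an enantioselective event whose sense and level are uncertain for this diene and dienophile. The chosen plan uses a ketone transfer hydrogenation and an SN2 inversion, each well understood, at the cost of more steps.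

Alternative 3: The cut is at C4–C4a and C3–C4 (both to the carbonyl carbon) and at O1–C2. Forward, 2-iodo-3,5-dimethoxyphenol A9, a one-carbon carbonyl source and 5-ethynyl-1,2,3-trimethoxybenzene A10 would give the ynone A11 by palladium-catalysed carbonylative coupling. A11 would close in the same pot by 6-endo-dig oxa-Michael addition to 5,7-dimethoxy-2-(3,4,5-trimethoxyphenyl)-4H-chromen-4-one A8. An enantioselective 1,4-reduction of the C2=C3 bond would then be needed to reach 19.
- In favour: three components, one step to the complete and fully methylated skeleton, stable intermediates and no protecting groups. On convergence, robustness and step count (about four) it is the better plan.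
- Against it here: A8 has no stereocentre, so the whole stereochemical problem is left to a late asymmetric conjugate reduction of an electron-rich chromone. Over-reduction to the flavan-4-ol level and base-induced racemisation of 19 threaten that step. A9 requires iodination between the hydroxyl and one methoxy group instead of between the two methoxy groups, which is the regiochemical problem that building ring A avoids. 5-exo closure of A11 to an aurone also competes.
- Comparison: if A9 is accessible the two plans are equal in securing the oxygenation pattern, by purchase in one case and by construction in the other. The chosen plan fixes C2 in its first step and transfers it by a stereospecific closure, whereas the alternative depends on a demanding enantioselective step at the very end.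

Key step: step 7

Assumption: the acetylide addition of step 4 is not expected to be usefully selective at the new carbinol carbon; compounds 7, 8 and 12 to 18 are drawn and named as the syn epimer, the other epimer at that carbon is carried through the same steps, and both converge in step 11, which removes the centre.

Step 1
Reactants: 1 ethyl 3-oxo-3-(3,4,5-trimethoxyphenyl)propanoate
Product: 2 ethyl (3R)-3-hydroxy-3-(3,4,5-trimethoxyphenyl)propanoate
Conditions: RuCl(p-cymene)[(R,R)-TsDPEN] (1 mol%), HCO2H–Et3N (5:2), 40 °C
Reagents that add atoms: none
Why: Noyori asymmetric transfer hydrogenation of an aryl ketone; the (R,R)-diamine ruthenium hydride places the aryl group against the arene ligand and delivers hydride to the Si face, which should give the 3R carbinol from an activated β-keto ester.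

Step 2
Reactants: 2 ethyl (3R)-3-hydroxy-3-(3,4,5-trimethoxyphenyl)propanoate
Product: 3 ethyl (3R)-3-(triethylsilyloxy)-3-(3,4,5-trimethoxyphenyl)propanoate
Conditions: TESCl, imidazole, CH2Cl2, 0 °C → rt
Reagents that add atoms: chlorotriethylsilane, CC[Si](Cl)(CC)CC
Why: Imidazole-promoted silylation of a secondary alcohol; triethylsilyl is chosen because it can later be removed in the presence of the bulkier silyl ether at the future C4.

Step 3
Reactants: 3 ethyl (3R)-3-(triethylsilyloxy)-3-(3,4,5-trimethoxyphenyl)propanoate
Product: 4 (3R)-3-(triethylsilyloxy)-3-(3,4,5-trimethoxyphenyl)propanal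
Conditions: i-Bu2AlH (1.1 equiv), CH2Cl2, −78 °C; MeOH, then aq. potassium sodium tartrate
Reagents that add atoms: none
Why: Partial reduction of an ester with one equivalent of hydride at −78 °C; the aldehyde is released only on work-up, so over-reduction should be avoided, and it is used crude and cold because a β-silyloxy aldehyde can eliminate.

Step 4
Reactants: 4 (3R)-3-(triethylsilyloxy)-3-(3,4,5-trimethoxyphenyl)propanal; 5 2-chloro-1,1-dimethoxyethane (chloroacetaldehyde dimethyl acetal)
Product: 7 (3S,5R)-1-methoxy-5-(triethylsilyloxy)-5-(3,4,5-trimethoxyphenyl)pent-1-yn-3-ol, via lithium methoxyacetylide 6 (not isolated)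
Conditions: 5, LiNEt2 (from Et2NH, n-BuLi; 3 equiv per 5), THF, 0 °C; then 4, −78 °C; aq. NH4Cl
Reagents that add atoms: none
Why: Twofold elimination and metalation of the chloroacetal by the lithium amide is the established way to a lithium alkoxyacetylide, and its 1,2-addition to the aldehyde at −78 °C should be faster than enolisation. The new carbinol centre forms without useful control (see the assumption), and the product is kept away from acid, which would trigger Meyer–Schuster rearrangement.

Step 5
Reactants: 7 (3S,5R)-1-methoxy-5-(triethylsilyloxy)-5-(3,4,5-trimethoxyphenyl)pent-1-yn-3-ol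
Product: 8 (3S,5R)-3-(tert-butyldimethylsilyloxy)-1-methoxy-5-(triethylsilyloxy)-5-(3,4,5-trimethoxyphenyl)pent-1-yne
Conditions: TBSCl, imidazole, DMF, rt
Reagents that add atoms: tert-butylchlorodimethylsilane, CC(C)(C)[Si](C)(C)Cl
Why: Silylation under basic conditions that the acid-sensitive ynol ether tolerates; the bulkier silyl group masks the future C4 oxygen so that no hydroxyl is present to trap ketenes in step 7.

Step 6
Reactants: 9 cyclobutane-1,3-dione
Product: 10 3-methoxycyclobut-2-en-1-one
Conditions: TMSCHN2, MeOH–Et2O, 0 °C
Reagents that add atoms: (trimethylsilyl)diazomethane, C[Si](C)(C)C=[N+]=[N-]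
Why: O-Methylation of a strongly acidic vinylogous acid (the enol form of the dione) by a diazoalkane; no base or heat is involved, so the strained ring should survive, and the volatile, hydrolytically labile product is used as a cold solution.

Step 7
Reactants: 10 3-methoxycyclobut-2-en-1-one; 8 (3S,5R)-3-(tert-butyldimethylsilyloxy)-1-methoxy-5-(triethylsilyloxy)-5-(3,4,5-trimethoxyphenyl)pent-1-yne
Product: 15 2-[(1S,3R)-1-(tert-butyldimethylsilyloxy)-3-(triethylsilyloxy)-3-(3,4,5-trimethoxyphenyl)propyl]-3,5-dimethoxyphenol, via 3-methoxyvinylketene 11 (not isolated), via vinylcyclobutenone adduct 12 (not isolated), via dienylketene 13 (not isolated), via cyclohexadienone tautomer 14 (not isolated)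
Conditions: 10 (1.5 equiv), toluene (degassed), sealed tube, 80 → 110 °C
Reagents that add atoms: none
Why: Danheiser benzannulation; the closest known reaction type is the thermal union of 3-alkylcyclobutenones with 1-alkoxy- or 1-siloxyalkynes to give resorcinol monoethers. Conrotatory four-electron opening of 10 gives ketene 11; the nucleophilic, chain-bearing carbon of ynol ether 8 attacks the ketene carbonyl carbon and the [2+2] cycloaddition closes to 12, forming C4a–C8a and C5–C6. A second four-electron opening gives dienylketene 13, whose six-electron disrotatory electrocyclisation forms C8–C8a and closes ring A as dienone 14, and enolisation gives phenol 15. No lasting stereocentre is created, since the sp3 ring carbon of 12 becomes aromatic C6, and the two silyloxy-bearing centres of the chain are spectators under neutral heating. The only selectivity needed is the regiochemistry of the [2+2] event, which the polarisation of the ynol ether secures by placing the chain ortho and the methoxy group meta to the new hydroxyl. The 3-methoxy group of 10 is a variation on the usual alkyl substituent and should slow ring opening, but 12, like the intermediate of every alkoxyalkyne benzannulation, is itself a 3-alkoxycyclobutenone that opens under these conditions. A methyl ynol ether cannot fragment by retro-ene loss of an alkene as ethyl or tert-butyl ynol ethers do on heating, and the excess of 10 covers ketene lost to dimerisation or to O-acylation of the hindered phenol.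

Step 8
Reactants: 15 2-[(1S,3R)-1-(tert-butyldimethylsilyloxy)-3-(triethylsilyloxy)-3-(3,4,5-trimethoxyphenyl)propyl]-3,5-dimethoxyphenol
Product: 16 2-[(1S,3R)-1-(tert-butyldimethylsilyloxy)-3-hydroxy-3-(3,4,5-trimethoxyphenyl)propyl]-3,5-dimethoxyphenol
Conditions: HF·pyridine, pyridine, THF, 0 °C
Reagents that add atoms: none
Why: Buffered fluoride desilylation; a secondary triethylsilyl ether should be cleaved far faster than the tert-butyldimethylsilyl ether, which is flanked by two ortho substituents, and the pyridine buffer keeps the medium from ionising the C4 benzylic position.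

Step 9
Reactants: 16 2-[(1S,3R)-1-(tert-butyldimethylsilyloxy)-3-hydroxy-3-(3,4,5-trimethoxyphenyl)propyl]-3,5-dimethoxyphenol
Product: 17 (2S,4S)-4-(tert-butyldimethylsilyloxy)-5,7-dimethoxy-2-(3,4,5-trimethoxyphenyl)chromane
Conditions: PPh3, DIAD, toluene, 0 °C → rt
Reagents that add atoms: none
Why: Intramolecular Mitsunobu etherification; the phenol displaces the activated hydroxyl in a 6-exo-tet SN2 process, so the R carbinol should give the 2S ether by inversion. A non-polar solvent and low temperature disfavour ionisation of the benzylic centre, whose two meta methoxy groups are not conjugating donors.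

Step 10
Reactants: 17 (2S,4S)-4-(tert-butyldimethylsilyloxy)-5,7-dimethoxy-2-(3,4,5-trimethoxyphenyl)chromane
Product: 18 (2S,4S)-5,7-dimethoxy-2-(3,4,5-trimethoxyphenyl)chroman-4-ol
Conditions: Bu4NF, THF, 0 °C → rt
Reagents that add atoms: none
Why: Fluoride cleavage of the remaining silyl ether under non-acidic conditions; with no free phenol and no carbonyl present, neither quinone-methide formation nor ring opening is possible, and the acid-sensitive flavan-4-ol is taken on without delay.

Step 11
Reactants: 18 (2S,4S)-5,7-dimethoxy-2-(3,4,5-trimethoxyphenyl)chroman-4-ol
Product: 19 (2S)-5,7-dimethoxy-2-(3,4,5-trimethoxyphenyl)chroman-4-one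
Conditions: Dess–Martin periodinane, pyridine, CH2Cl2, 0 °C → rt
Reagents that add atoms: none
Why: Dess–Martin oxidation of a secondary benzylic alcohol under pyridine buffering; the conditions are neither basic enough for retro-oxa-Michael opening nor acidic enough to ionise C4, so the 2S centre should be retained while the uncontrolled C4 centre is removed.

Compound list

1 | ethyl 3-oxo-3-(3,4,5-trimethoxyphenyl)propanoate | CCOC(=O)CC(=O)c1cc(OC)c(OC)c(OC)c1 | starting material
2 | ethyl (3R)-3-hydroxy-3-(3,4,5-trimethoxyphenyl)propanoate | CCOC(=O)C[C@@H](O)c1cc(OC)c(OC)c(OC)c1 | intermediate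
3 | ethyl (3R)-3-(triethylsilyloxy)-3-(3,4,5-trimethoxyphenyl)propanoate | CCOC(=O)C[C@@H](O[Si](CC)(CC)CC)c1cc(OC)c(OC)c(OC)c1 | intermediate
4 | (3R)-3-(triethylsilyloxy)-3-(3,4,5-trimethoxyphenyl)propanal | O=CC[C@@H](O[Si](CC)(CC)CC)c1cc(OC)c(OC)c(OC)c1 | intermediate
5 | 2-chloro-1,1-dimethoxyethane | COC(CCl)OC | starting material
6 | lithium methoxyacetylide | [Li]C#COC | intermediate (not isolated)
7 | (3S,5R)-1-methoxy-5-(triethylsilyloxy)-5-(3,4,5-trimethoxyphenyl)pent-1-yn-3-ol | COC#C[C@@H](O)C[C@@H](O[Si](CC)(CC)CC)c1cc(OC)c(OC)c(OC)c1 | intermediate
8 | (3S,5R)-3-(tert-butyldimethylsilyloxy)-1-methoxy-5-(triethylsilyloxy)-5-(3,4,5-trimethoxyphenyl)pent-1-yne | COC#C[C@@H](O[Si](C)(C)C(C)(C)C)C[C@@H](O[Si](CC)(CC)CC)c1cc(OC)c(OC)c(OC)c1 | intermediate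
9 | cyclobutane-1,3-dione | O=C1CC(=O)C1 | starting material
10 | 3-methoxycyclobut-2-en-1-one | COC1=CC(=O)C1 | intermediate
11 | 3-methoxybuta-1,3-dien-1-one | C=C(OC)C=C=O | intermediate (not isolated)
12 | 3-methoxy-4-(1-methoxyethenyl)-2-[(1S,3R)-1-(tert-butyldimethylsilyloxy)-3-(triethylsilyloxy)-3-(3,4,5-trimethoxyphenyl)propyl]cyclobut-2-en-1-one | C=C(OC)C1C(=O)C(=C1OC)[C@@H](O[Si](C)(C)C(C)(C)C)C[C@@H](O[Si](CC)(CC)CC)c2cc(OC)c(OC)c(OC)c2 | intermediate (not isolated)
13 | (3E)-3,5-dimethoxy-2-[(1S,3R)-1-(tert-butyldimethylsilyloxy)-3-(triethylsilyloxy)-3-(3,4,5-trimethoxyphenyl)propyl]hexa-1,3,5-trien-1-one | C=C(OC)/C=C(/OC)C(=C=O)[C@@H](O[Si](C)(C)C(C)(C)C)C[C@@H](O[Si](CC)(CC)CC)c1cc(OC)c(OC)c(OC)c1 | intermediate (not isolated)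
14 | 3,5-dimethoxy-2-[(1S,3R)-1-(tert-butyldimethylsilyloxy)-3-(triethylsilyloxy)-3-(3,4,5-trimethoxyphenyl)propyl]cyclohexa-2,4-dien-1-one | COC1=CC(OC)=C(C(=O)C1)[C@@H](O[Si](C)(C)C(C)(C)C)C[C@@H](O[Si](CC)(CC)CC)c2cc(OC)c(OC)c(OC)c2 | intermediate (not isolated)
15 | 2-[(1S,3R)-1-(tert-butyldimethylsilyloxy)-3-(triethylsilyloxy)-3-(3,4,5-trimethoxyphenyl)propyl]-3,5-dimethoxyphenol | COc1cc(O)c([C@@H](O[Si](C)(C)C(C)(C)C)C[C@@H](O[Si](CC)(CC)CC)c2cc(OC)c(OC)c(OC)c2)c(OC)c1 | intermediate
16 | 2-[(1S,3R)-1-(tert-butyldimethylsilyloxy)-3-hydroxy-3-(3,4,5-trimethoxyphenyl)propyl]-3,5-dimethoxyphenol | COc1cc(O)c([C@@H](O[Si](C)(C)C(C)(C)C)C[C@@H](O)c2cc(OC)c(OC)c(OC)c2)c(OC)c1 | intermediate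
17 | (2S,4S)-4-(tert-butyldimethylsilyloxy)-5,7-dimethoxy-2-(3,4,5-trimethoxyphenyl)chromane | COc1cc(OC)c2c(c1)O[C@H](c1cc(OC)c(OC)c(OC)c1)C[C@@H]2O[Si](C)(C)C(C)(C)C | intermediate
18 | (2S,4S)-5,7-dimethoxy-2-(3,4,5-trimethoxyphenyl)chroman-4-ol | COc1cc(OC)c2c(c1)O[C@H](c1cc(OC)c(OC)c(OC)c1)C[C@@H]2O | intermediate
19 | (2S)-5,7-dimethoxy-2-(3,4,5-trimethoxyphenyl)chroman-4-one | COc1cc(OC)c2c(c1)O[C@H](c1cc(OC)c(OC)c(OC)c1)CC2=O | target

Total step count: 11. Longest linear sequence: 10 steps (steps 1 to 5 and 7 to 11, from 1 to 19); step 6 is a one-step branch.

Steps least certain to work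

Step 7 (key step). The donor-substituted four-membered ring of 10 is expected to open more slowly than alkyl analogues. The temperature needed may then reach the range where the product loses silanol from C4 (ionisation assisted by the ortho hydroxyl), or where the ketene is consumed by dimerisation or by acylating the product phenol. Fallback, setting out from 8: the ketene is generated by light instead of heat. 1-Diazo-3-methoxybut-3-en-2-one F1, made by diazo transfer to the corresponding enone, would be irradiated with 8 at room temperature. Photochemical Wolff rearrangement should give the same ketene 11 without heating a donor-substituted cyclobutenone, cycloaddition should give 12, and brief warming to about 80 °C should carry the sequence through 13 and 14. The route is rejoined at 15.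

Step 9. Ionisation of the activated benzylic carbinol may compete with SN2 closure and erode the enantiomeric purity, and elimination to the styrene-type alkene is a second loss channel. Fallback, setting out from 15: the closure is run as a phenoxide displacement of a sulfonate. The phenol would be acetylated to 2-[(1S,3R)-1-(tert-butyldimethylsilyloxy)-3-(triethylsilyloxy)-3-(3,4,5-trimethoxyphenyl)propyl]-3,5-dimethoxyphenyl acetate F2. The triethylsilyl ether would be removed as in step 8 to give the carbinol F3, which would be converted at low temperature into the methanesulfonate F4. Methanolysis of the acetate with K2CO3 at 0 °C would release the phenoxide next to the leaving group, and 6-exo-tet closure with inversion should rejoin the route at 17.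

Step 8. Desilylation may not stop at the less hindered silyl ether, or the weakly acidic fluoride medium may ionise the C4 position with the help of the free ortho phenol. Fallback, setting out from 15: protecting-group differentiation is replaced by chemoselective activation. Excess Bu4NF under basic, non-ionising conditions would remove both silyl groups to give 2-[(1S,3R)-1,3-dihydroxy-3-(3,4,5-trimethoxyphenyl)propyl]-3,5-dimethoxyphenol F5. A Mitsunobu cyclisation would then rely on activation of the unhindered carbinol only, the C4 carbinol being flanked by two ortho substituents and hydrogen-bonded to the phenol. This closure carries its own risk of activation at C4. The route is rejoined at 18.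

Step 4. The strongly basic mixture, which also holds an amine and an alkoxide, may enolise the aldehyde and expel the β-silyloxy group, and acid on work-up may rearrange the hydroxy ynol ether. Fallback, setting out from 3: the carbon–carbon bond is made on an amide instead of an aldehyde. The ester would be converted with MeNH(OMe)·HCl and i-PrMgCl into (3R)-N-methoxy-N-methyl-3-(triethylsilyloxy)-3-(3,4,5-trimethoxyphenyl)propanamide F6. Acetylide 6 should add once to give (5R)-1-methoxy-5-(triethylsilyloxy)-5-(3,4,5-trimethoxyphenyl)pent-1-yn-3-one F7. A Corey–Bakshi–Shibata reduction with catecholborane in an aprotic solvent at low temperature should give the carbinol, and would also allow its configuration to be set by the catalyst. The route is rejoined at 7.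

Further compounds

F1 | step 7 | 1-diazo-3-methoxybut-3-en-2-one | C=C(OC)C(=O)C=[N+]=[N-]
F2 | step 9 | 2-[(1S,3R)-1-(tert-butyldimethylsilyloxy)-3-(triethylsilyloxy)-3-(3,4,5-trimethoxyphenyl)propyl]-3,5-dimethoxyphenyl acetate | COc1cc(OC(C)=O)c([C@@H](O[Si](C)(C)C(C)(C)C)C[C@@H](O[Si](CC)(CC)CC)c2cc(OC)c(OC)c(OC)c2)c(OC)c1
F3 | step 9 | 2-[(1S,3R)-1-(tert-butyldimethylsilyloxy)-3-hydroxy-3-(3,4,5-trimethoxyphenyl)propyl]-3,5-dimethoxyphenyl acetate | COc1cc(OC(C)=O)c([C@@H](O[Si](C)(C)C(C)(C)C)C[C@@H](O)c2cc(OC)c(OC)c(OC)c2)c(OC)c1
F4 | step 9 | 2-[(1S,3R)-1-(tert-butyldimethylsilyloxy)-3-(methanesulfonyloxy)-3-(3,4,5-trimethoxyphenyl)propyl]-3,5-dimethoxyphenyl acetate | COc1cc(OC(C)=O)c([C@@H](O[Si](C)(C)C(C)(C)C)C[C@@H](OS(C)(=O)=O)c2cc(OC)c(OC)c(OC)c2)c(OC)c1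
F5 | step 8 | 2-[(1S,3R)-1,3-dihydroxy-3-(3,4,5-trimethoxyphenyl)propyl]-3,5-dimethoxyphenol | COc1cc(O)c([C@@H](O)C[C@@H](O)c2cc(OC)c(OC)c(OC)c2)c(OC)c1
F6 | step 4 | (3R)-N-methoxy-N-methyl-3-(triethylsilyloxy)-3-(3,4,5-trimethoxyphenyl)propanamide | CON(C)C(=O)C[C@@H](O[Si](CC)(CC)CC)c1cc(OC)c(OC)c(OC)c1
F7 | step 4 | (5R)-1-methoxy-5-(triethylsilyloxy)-5-(3,4,5-trimethoxyphenyl)pent-1-yn-3-one | COC#CC(=O)C[C@@H](O[Si](CC)(CC)CC)c1cc(OC)c(OC)c(OC)c1
A1 | alternative 1 | (S)-5,7-dihydroxy-2-(3,4,5-trimethoxyphenyl)chroman-4-one | Oc1cc(O)c2c(c1)O[C@H](c1cc(OC)c(OC)c(OC)c1)CC2=O
A2 | alternative 1 | (E)-3-(3,4,5-trimethoxyphenyl)prop-2-enoic acid (3,4,5-trimethoxycinnamic acid) | COc1cc(/C=C/C(=O)O)cc(OC)c1OC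
A3 | alternative 1 | (E)-1-(2,4,6-trihydroxyphenyl)-3-(3,4,5-trimethoxyphenyl)prop-2-en-1-one | COc1cc(/C=C/C(=O)c2c(O)cc(O)cc2O)cc(OC)c1OC
A4 | alternative 2 | (2S,4S)-4,5,7-trimethoxy-2-(3,4,5-trimethoxyphenyl)chromane | COc1cc(OC)c2c(c1)O[C@H](c1cc(OC)c(OC)c(OC)c1)C[C@@H]2OC
A5 | alternative 2 | 2-hydroxy-4,6-dimethoxybenzaldehyde | COc1cc(O)c(C=O)c(OC)c1
A6 | alternative 2 | 5-ethenyl-1,2,3-trimethoxybenzene (3,4,5-trimethoxystyrene) | C=Cc1cc(OC)c(OC)c(OC)c1
A7 | alternative 2 | 3,5-dimethoxy-6-(methoxymethylidene)cyclohexa-2,4-dien-1-one | COC=C1C(=O)C=C(OC)C=C1OC
A8 | alternative 3 | 5,7-dimethoxy-2-(3,4,5-trimethoxyphenyl)-4H-chromen-4-one | COc1cc(OC)c2c(c1)OC(c1cc(OC)c(OC)c(OC)c1)=CC2=O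
A9 | alternative 3 | 2-iodo-3,5-dimethoxyphenol | COc1cc(O)c(I)c(OC)c1
A10 | alternative 3 | 5-ethynyl-1,2,3-trimethoxybenzene | C#Cc1cc(OC)c(OC)c(OC)c1
A11 | alternative 3 | 1-(2-hydroxy-4,6-dimethoxyphenyl)-3-(3,4,5-trimethoxyphenyl)prop-2-yn-1-one | COc1cc(O)c(C(=O)C#Cc2cc(OC)c(OC)c(OC)c2)c(OC)c1
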